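**Retrosynthetic overview**

1. Urea C–N bonds: target 9 ⇒ two molecules of benzylammonium chloride 6 plus one carbonyl from CDI 7 (last step, symmetrical coupling).
2. Functional-group change: amine 6 ⇐ nitromethyl catechol 4 (Zn/HCl).
3. Key aryl–CH2 bond: 4 ⇒ methanenitronate (an aminomethyl carbanion equivalent, so the normally electrophilic α-amino carbon acts as the nucleophile) plus the electrophilic β-carbon C4 of tetrabromo-ortho-benzoquinone 1, by addition–elimination of bromide and then reduction.
4. Rings: none is built. The carbocycle of each half is bought as quinone 1 and re-aromatised to the catechol in the key step.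

Assumption: the target has no stereocentre and is achiral, so there is no enantiomer to select; the route delivers the single constitutional isomer drawn. Quinone 1 (o-bromanil) is taken as a catalogue compound.

**Route**

Step 1
Reactants: 1 tetrabromo-ortho-benzoquinone (3,4,5,6-tetrabromocyclohexa-3,5-diene-1,2-dione); 2 nitromethane
Product: 4 3,4,6-tribromo-5-(nitromethyl)benzene-1,2-diol, via nitromethyl ortho-quinone 3 (not isolated)
Conditions: 2 (5 equiv), Cs2CO3 (2.2 equiv), MeCN, N2, −20 °C to 0 °C, 1 added dropwise; then poured into cold aq Na2S2O4 (3 equiv); 1 M HCl work-up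
Reagents that add atoms: nitromethane, C[N+](=O)[O-]
Why: Proposed new method: cesium methanenitronate attacks C4 of the tetrabromo-ortho-quinone, which is a vinylogous acyl bromide, and bromide is expelled (nucleophilic vinylic substitution by addition–elimination); quinone 3 is at once deprotonated to a delocalised aci-nitro/quinone-methide anion that resists a second substitution, and dithionite, present before acidification so that water cannot add to the protonated quinone methide, reduces it to catechol 4; the closest known reaction type is the replacement of halogen in chloranil or 2,3-dichloro-1,4-naphthoquinone by malonate and nitroalkane anions; no stereocentre is formed.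

Step 2
Reactants: 4 3,4,6-tribromo-5-(nitromethyl)benzene-1,2-diol
Product: 6 5-(aminomethyl)-3,4,6-tribromobenzene-1,2-diol hydrochloride, via benzylic hydroxylamine 5 (not isolated)
Conditions: Zn dust (10 equiv), conc. HCl, EtOH, 0 °C to rt; filtered, crystallised from cold 2 M HCl
Reagents that add atoms: hydrogen chloride, Cl
Why: Dissolving-metal reduction of a primary nitroalkane (Zn/HCl) runs through the oxime and hydroxylamine 5 to the primary amine; aryl C–Br bonds are not cleaved by Zn in cold acid, and the product is kept as its ammonium salt so that the para-hydroxybenzylamine can neither eliminate to a quinone methide nor oxidise in air.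

Step 3
Reactants: 6 5-(aminomethyl)-3,4,6-tribromobenzene-1,2-diol hydrochloride (2 equiv); 7 1,1'-carbonyldiimidazole (1 equiv)
Product: 9 1,3-bis[(2,3,6-tribromo-4,5-dihydroxyphenyl)methyl]urea, via acylimidazole 8 (not isolated)
Conditions: 7 (0.5 equiv per amine, added slowly), iPr2NEt (2.2 equiv per amine), DMF, N2, 0 °C then 50 °C; 1 M HCl work-up
Reagents that add atoms: 1,1'-carbonyldiimidazole, O=C(n1ccnc1)n1ccnc1
Why: Carbonyl-transfer urea synthesis: the freed primary amine is acylated by CDI to acylimidazole 8, which a second amine attacks to give the symmetrical urea; any O-acyl species formed at the acidic, electron-poor catechol are activated aryl carbonates or carbamates that pass the carbonyl on to the amine on warming, so the urea is the thermodynamic sink.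

**Compound list**

1 | 3,4,5,6-tetrabromocyclohexa-3,5-diene-1,2-dione (tetrabromo-ortho-benzoquinone, o-bromanil) | O=C1C(=O)C(Br)=C(Br)C(Br)=C1Br | starting material
2 | nitromethane | C[N+](=O)[O-] | starting material
3 | 3,4,6-tribromo-5-(nitromethyl)cyclohexa-3,5-diene-1,2-dione (present in the flask as its cesium aci-nitro salt) | O=C1C(=O)C(Br)=C(Br)C(C[N+](=O)[O-])=C1Br | intermediate (not isolated)
4 | 3,4,6-tribromo-5-(nitromethyl)benzene-1,2-diol | [O-][N+](=O)Cc1c(Br)c(O)c(O)c(Br)c1Br | intermediate
5 | 3,4,6-tribromo-5-[(hydroxyamino)methyl]benzene-1,2-diol | ONCc1c(Br)c(O)c(O)c(Br)c1Br | intermediate (not isolated)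
6 | 5-(aminomethyl)-3,4,6-tribromobenzene-1,2-diol hydrochloride | NCc1c(Br)c(O)c(O)c(Br)c1Br.Cl | intermediate
7 | 1,1'-carbonyldiimidazole | O=C(n1ccnc1)n1ccnc1 | starting material
8 | N-[(2,3,6-tribromo-4,5-dihydroxyphenyl)methyl]imidazole-1-carboxamide | O=C(NCc1c(Br)c(O)c(O)c(Br)c1Br)n1ccnc1 | intermediate (not isolated)
9 | 1,3-bis[(2,3,6-tribromo-4,5-dihydroxyphenyl)methyl]urea | O=C(NCc1c(Br)c(O)c(O)c(Br)c1Br)NCc1c(Br)c(O)c(O)c(Br)c1Br | target

**Step count and risks**

Total steps: 3. Longest linear sequence: 3.

Steps most likely to fail, in order of risk: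

Step 1. The risks are electron transfer from the nitronate to the strongly oxidising quinone, attack at C3 or on bromine instead of C4, and hydration of the protonated quinone methide to the aldehyde. The fallback sets out again from 1 and uses the far less basic and less reducing anion of ethyl nitroacetate (K2CO3, MeCN, 0 °C). This anion undergoes the same addition–elimination at C4, as malonate-type anions do with haloquinones, and gives ethyl 2-nitro-2-(2,5,6-tribromo-3,4-dioxocyclohexa-1,5-dien-1-yl)acetate F1 as its potassium salt. Aqueous Na2S2O4 reduces it in the same flask to racemic ethyl 2-nitro-2-(2,3,6-tribromo-4,5-dihydroxyphenyl)acetate F2. LiOH in THF/water followed by acidification gives 2-nitro-2-(2,3,6-tribromo-4,5-dihydroxyphenyl)acetic acid F3, which loses CO2 at room temperature and comes back to the route at 4.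

Step 2. The risks are partial loss of aryl bromine and stalling at the oxime or at hydroxylamine 5. The fallback sets out from 4 and avoids the amine altogether. Aqueous TiCl3 buffered with NH4OAc in THF turns the primary nitro group into the aldehyde (reductive Nef reaction through the imine) and gives 2,3,6-tribromo-4,5-dihydroxybenzaldehyde F4. Reductive alkylation of urea (0.5 equiv) with this aldehyde, using Et3SiH and TFA in MeCN at 60 °C, passes through 1-[(2,3,6-tribromo-4,5-dihydroxyphenyl)methyl]urea F5 and comes back to the route at target 9, so step 3 is bypassed as well.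

Step 3. The risk is that CDI is consumed at the catechol and that the resulting carbonates and carbamates do not funnel fully to the urea. The fallback sets out from 6 and masks the catechol for the duration of the coupling. Et3N (1 equiv) and then N,O-bis(trimethylsilyl)acetamide (2.5 equiv) in CH2Cl2 give [2,3,6-tribromo-4,5-bis(trimethylsilyloxy)phenyl]methanamine F6. CDI 7 (0.5 equiv) converts it through N-{[2,3,6-tribromo-4,5-bis(trimethylsilyloxy)phenyl]methyl}imidazole-1-carboxamide F7 into 1,3-bis{[2,3,6-tribromo-4,5-bis(trimethylsilyloxy)phenyl]methyl}urea F8. MeOH with a trace of HCl then removes the four silyl groups and comes back to the route at 9.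

**Further compounds**

F1 | step 1 | ethyl 2-nitro-2-(2,5,6-tribromo-3,4-dioxocyclohexa-1,5-dien-1-yl)acetate | CCOC(=O)C([N+](=O)[O-])C1=C(Br)C(=O)C(=O)C(Br)=C1Br
F2 | step 1 | ethyl 2-nitro-2-(2,3,6-tribromo-4,5-dihydroxyphenyl)acetate (racemic) | CCOC(=O)C([N+](=O)[O-])c1c(Br)c(O)c(O)c(Br)c1Br
F3 | step 1 | 2-nitro-2-(2,3,6-tribromo-4,5-dihydroxyphenyl)acetic acid (racemic) | OC(=O)C([N+](=O)[O-])c1c(Br)c(O)c(O)c(Br)c1Br
F4 | step 2 | 2,3,6-tribromo-4,5-dihydroxybenzaldehyde | O=Cc1c(Br)c(O)c(O)c(Br)c1Br
F5 | step 2 | 1-[(2,3,6-tribromo-4,5-dihydroxyphenyl)methyl]urea | NC(=O)NCc1c(Br)c(O)c(O)c(Br)c1Br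
F6 | step 3 | [2,3,6-tribromo-4,5-bis(trimethylsilyloxy)phenyl]methanamine | NCc1c(Br)c(O[Si](C)(C)C)c(O[Si](C)(C)C)c(Br)c1Br
F7 | step 3 | N-{[2,3,6-tribromo-4,5-bis(trimethylsilyloxy)phenyl]methyl}imidazole-1-carboxamide | O=C(NCc1c(Br)c(O[Si](C)(C)C)c(O[Si](C)(C)C)c(Br)c1Br)n1ccnc1
F8 | step 3 | 1,3-bis{[2,3,6-tribromo-4,5-bis(trimethylsilyloxy)phenyl]methyl}urea | O=C(NCc1c(Br)c(O[Si](C)(C)C)c(O[Si](C)(C)C)c(Br)c1Br)NCc1c(Br)c(O[Si](C)(C)C)c(O[Si](C)(C)C)c(Br)c1Br
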